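## Analysis of the target

Target 30 is an all-epicatechin procyanidin trimer. Three flavan-3-ol units (T, M, L) each consist of a phloroglucinol-type ring A fused to the pyran ring C, with a catechol ring B on C2; C4 of T is bonded to C6 of M, and C4 of M to C6 of L. There are eight stereocentres. C2 and C3 of every unit are (2R,3R) with aryl and hydroxyl cis, and C4 of T and of M carries the next unit trans to the C3 oxygen (4β). The molecule has fifteen free hydroxyls and three air-sensitive catechols. Its two interflavan C4–C6 bonds are benzylic to a trioxygenated ring and cleave by retro-Friedel–Crafts ionisation in acid; with free phenols C2 also epimerises in base. The difficulties are the 4→6 connectivity (C8 of a flavan-3-ol is intrinsically the more nucleophilic position) and the cis-2,3 relationship, which is the less stable one and is lost easily when C3 sits next to a carbonyl or C2 ionises. The strategy rests on unit L: on its ring A, O1 (on C8a) and C4 (on C4a) are on neighbouring carbons, and unit M is on C6, between the C5 and C7 oxygens and para to C8a. Ring A of L is therefore a phloroglucinol bonded to C4 of M through the carbon between two of its oxygens, and its third oxygen marks the carbon that becomes C8a. An aryne across C8a–C4a, flanked on the C4a side by the C5 oxygen, can take up O1 and C4 in one operation, so the 6-versus-8 question never arises for the M–L bond.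

## Retrosynthetic reasoning

30 from 29. All fifteen O–H bonds are masked as benzyl ethers, and the C8–Br bonds on units T and M are kept to the end. Cutting O–benzyl and C–Br last lets one neutral hydrogenolysis expose the oxidation-prone, acid-labile polyphenol.

29 from 28 and 27. C4 of unit L is the only carbon whose oxidation level changes. The methylene is traced through alcohol 28 to ketone 27, because the ring closure delivers C4 as a carbonyl. The forward steps must reduce the ketone without enolising toward the cis C3 centre, then ionise C4 and deliver hydride without breaking the interflavan bonds.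

27 from 16 and 23 (key disconnection). O1–C8a and C4–C4a of unit L are cut together.
- They lie on adjacent carbons of ring A, which is the pattern an aryne delivers.
- Both stereocentres of unit L stay in the three-carbon acyclic amide 23, and the heavy half becomes the T–M dimer carrying a plain aryl ring, 16.
- Cutting C4(M)–C6(L) instead would bring back the C6/C8 problem on unit L. Cutting O1–C2 or C2–C3 would mean creating stereocentres on the largest intermediate.
- The forward reaction has four requirements: alkoxide 24 must add to aryne 25 at C8a and not at C4a; the aryl anion must close onto the amide faster than it is protonated; 24 must be arylated before it fragments by retro-aldol; and adduct 26 must hold the ketone back until work-up.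

23 from 22, then 19 and 20, then 17 and 18. The C2–C3 bond of the future unit L is an aldol bond. The syn relationship comes from a Z-enolate and the absolute configuration from auxiliary 17, which is exchanged for the N-methoxy-N-methyl amide afterwards.

16 from 13 and 12. The triflate O–S bond and the aryl C–Si bond are traced, through silyl ether 14 and phenoxide 15, to ortho-iodophenol 13, and the C–I bond to phenol 12. The exchange must distinguish iodine from the two bromines, and the iodination must pick the one ring that carries a free phenol.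

12 from 11, 10 and 9. The three oxygens of the new aryl ring must be told apart: the one para to C4 of unit M ends as the triflate, the two ortho ones as benzyl ethers. In triol 9 only the para hydroxyl has no ortho substituent, so a bulky silyl group goes there (10), the others are benzylated (11) and the silyl group is removed.

9 from 7 and 8. The C4(M)–aryl bond is cut to the C4 cation of the dimer and phloroglucinol 8. Because 8 has three equivalent positions, only one constitution can form. The forward reaction must set 4β, which attack trans to the C3 benzyloxy group ensures.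

7 from 5 and 6. The C4(T)–C6(M) bond is cut. Both partners carry bromine on C8: on 6 it forces attack at C6, on 5 it removes the most nucleophilic site and so limits self-condensation. Different C4 leaving groups (ether in 5, aryl sulfide in 6) allow the two cation couplings to be run one after the other.

5 and 6 from 4, 3, 2 and 1. Both building blocks come from one intermediate, 4, made from (−)-epicatechin 1 by phenol benzylation, C8 bromination and C3 benzylation; this supplies C2 and C3 of units T and M.

## Alternatives that were turned down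

Alternative 1: ring A of unit M by benzannulation.
- Disconnection: all six carbons of ring A of unit M are assembled on C4 of unit T.
- Key step: irradiation of diazo ketone A1 triggers Wolff rearrangement to a vinylketene. This adds silyloxyalkyne A2 and, after four-electron ring opening and six-electron closure, gives phenol A3 (Danheiser benzannulation).
- For: the constitution is unambiguous and no cation coupling is needed for the T–M bond. The three oxygens of the new ring emerge already differentiated. On that point it is stronger than the chosen route, which spends steps 8–10 telling the para oxygen of 9 from the ortho ones.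
- Against: A1 needs a one-carbon-extended 4β substituent on unit T and a diazo transfer next to a hindered stereocentre. Photolysis of a diazo ketone beside five benzyl ethers and three electron-rich arenes invites C–H insertion and arene cyclopropanation in competition with the vinyl shift. A3 is only ring A of M: ring C of M with three stereocentres and the whole of unit L remain.
- Comparison: the chosen key step closes the last ring with all eight stereocentres in place, whereas this one would be followed by well over ten further steps. In place of built-in oxygen differentiation the chosen route offers a symmetric nucleophile (8) and one steric silylation.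

Alternative 2: ring C of unit M by ketyl–aldehyde pinacol.
- Disconnection: C3–C4 of unit M.
- Key step: SmI2 (divalent samarium) reduces the diaryl ketone of keto aldehyde A4 to a ketyl, which adds to the tethered aldehyde and closes ring C as cis-3,4-diol A5. The tertiary C4 carbinol carries the aryl that is to become ring A of unit L.
- For: ketyl–carbonyl cyclisation to cis-diols is a known reaction type, so precedent is stronger than for step 16. The aryl enters as an organometallic reagent at a defined carbon, so no selective protection is needed.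
- Against: the aldehyde α-carbon of A4 is the future C2, an α-aryl-α-aryloxy centre that enolises and eliminates easily. A diaryl ketyl is persistent and may simply be reduced. The C2/C3 relationship rests on one α-stereocentre. The tertiary C4 hydroxyl must then be replaced by hydrogen, and hydride adds to the C4 cation trans to the C3 oxygen, which leaves the aryl cis (4α), the wrong epimer.
- Comparison: the chosen route sets 4β by letting the arene attack the cation, needs no deoxygenation at a stereocentre, and does not leave ring C of unit L still to be made.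

Alternative 3: ring C of unit L by double inversion.
- Disconnection: O1–C2 of unit L.
- Key step: carbonate deprotonates the phenol of bromo formate A6, and the phenoxide displaces the benzylic bromide with inversion to give 3-O-formate A7. The bromide itself comes from a diol with inversion.
- For: every operation has close precedent in flavan-3-ol synthesis, only mild base is used, and C4 arrives as CH2, so steps 17 and 18 would be unnecessary. On precedent and redox economy it is stronger than the chosen route.
- Against: the 3,4-dialkoxybenzylic bromide ionises, so the displacement leaks toward the trans isomer. The three-carbon chain has to be attached by acid-mediated cinnamylation next to acid-labile interflavan bonds. C2 and C3 would be created on the heaviest intermediate over five to six linear steps.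
- Comparison: the chosen route sets C2 and C3 of unit L separately by an auxiliary-controlled syn-aldol, can purify 23 to one isomer, and spends one step on the ring. What it gives up is precedent for that step.

Key step: step 16

Remarks on the chemistry:
- "T–M" below means the (4β→6)-linked dimer of two 8-bromo-3,5,7,3',4'-penta-O-benzylepicatechin units.
- The two C8 bromines are kept as spectator groups in precursor 16 and product 27 and leave in step 19.
- The C4 configuration of 26 and 28 is left open because that centre is removed.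

## Route

Step 1
Reactants: 1 (−)-epicatechin
Product: 2 5,7,3',4'-tetra-O-benzyl-(−)-epicatechin
Conditions: BnBr, K2CO3, DMF, 0 °C → rt
Reagents that add atoms: benzyl bromide, BrCc1ccccc1
Why: Williamson etherification of the four phenols; carbonate does not deprotonate the C3 alcohol and should not disturb C2 at this temperature.

Step 2
Reactants: 2 5,7,3',4'-tetra-O-benzyl-(−)-epicatechin
Product: 3 8-bromo-5,7,3',4'-tetra-O-benzyl-(−)-epicatechin
Conditions: NBS (1.0 equiv), CH2Cl2, −78 → 0 °C
Reagents that add atoms: N-bromosuccinimide, O=C1CCC(=O)N1Br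
Why: Electrophilic aromatic bromination; C8 is the most nucleophilic and least hindered ring A position (C6 lies between two benzyloxy groups), and the bromide later blocks C8 in every cation coupling.

Step 3
Reactants: 3 8-bromo-5,7,3',4'-tetra-O-benzyl-(−)-epicatechin
Product: 4 8-bromo-3,5,7,3',4'-penta-O-benzyl-(−)-epicatechin
Conditions: NaH, BnBr, DMF, 0 °C → rt
Reagents that add atoms: benzyl bromide, BrCc1ccccc1
Why: Williamson etherification of the C3 alkoxide; it removes the last acidic hydrogen, so that in the key step only the hydroxy amide can be deprotonated.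

Step 4
Reactants: 4 8-bromo-3,5,7,3',4'-penta-O-benzyl-(−)-epicatechin
Product: 5 8-bromo-3,5,7,3',4'-penta-O-benzyl-4β-(2-ethoxyethoxy)epicatechin (C4–O trans to C3–OBn)
Conditions: DDQ, 2-ethoxyethanol, CH2Cl2, rt
Reagents that add atoms: 2-ethoxyethanol, CCOCCO
Why: DDQ abstracts hydride from the C4–H activated by the 5,7-dioxygenated ring (oxidative benzylic etherification), and the alcohol traps the cation trans to the C3 benzyloxy group, giving 4β.

Step 5
Reactants: 5 8-bromo-3,5,7,3',4'-penta-O-benzyl-4β-(2-ethoxyethoxy)epicatechin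
Product: 6 8-bromo-3,5,7,3',4'-penta-O-benzyl-4β-(2,6-dimethylphenylthio)epicatechin
Conditions: 2,6-dimethylbenzenethiol, BF3·OEt2, CH2Cl2, −78 → −40 °C
Reagents that add atoms: 2,6-dimethylbenzenethiol, Cc1cccc(C)c1S
Why: Lewis-acid SN1 exchange at C4 (thiolysis type) with capture from the β face; the di-ortho-substituted aryl sulfide stays silent toward hard Lewis acids and is too hindered to pass its sulfur on to another cation.

Step 6
Reactants: 5 8-bromo-3,5,7,3',4'-penta-O-benzyl-4β-(2-ethoxyethoxy)epicatechin (electrophile); 6 8-bromo-3,5,7,3',4'-penta-O-benzyl-4β-(2,6-dimethylphenylthio)epicatechin (nucleophile, 3 equiv)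
Product: 7 T–M sulfide: the T–M dimer with 4β-(2,6-dimethylphenylthio) on C4 of unit M
Conditions: Me3SiOTf (0.3 equiv), 4 Å molecular sieves, CH2Cl2, −78 → −40 °C
Reagents that add atoms: none
Why: Friedel–Crafts-type interflavan coupling with halogen capping and orthogonal leaving groups: only the C4 ether of 5 ionises, and the cation attacks C6 of 6 (C8 blocked) trans to the C3 benzyloxy group, which sets C4 of unit T as 4β; excess 6 and the bromine on 5 suppress self-condensation.

Step 7
Reactants: 7 T–M sulfide; 8 phloroglucinol (10 equiv)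
Product: 9 T–M with a 2,4,6-trihydroxyphenyl group on C4β of unit M
Conditions: AgBF4, 2,6-di-tert-butyl-4-methylpyridine, THF, 0 °C, dark
Reagents that add atoms: none
Why: Thiophilic activation of the C4 sulfide and capture of the cation by phloroglucinol (the reaction type of phloroglucinolysis); the three positions of 8 are equivalent, so one constitution results, attack trans to C3–OBn sets C4 of unit M as 4β, and the excess of 8 prevents double alkylation.

Step 8
Reactants: 9 T–M with a 2,4,6-trihydroxyphenyl group on C4β of unit M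
Product: 10 T–M with a 2,6-dihydroxy-4-(triisopropylsilyloxy)phenyl group on C4β of unit M
Conditions: TIPSCl (1.05 equiv), imidazole, DMF, −20 → 0 °C
Reagents that add atoms: chlorotriisopropylsilane, CC(C)[Si](Cl)(C(C)C)C(C)C
Why: Silylation under steric control: the hydroxyl para to the flavanyl group is the only one without an ortho substituent, whereas the other two are each flanked by C4 of unit M.

Step 9
Reactants: 10 T–M with a 2,6-dihydroxy-4-(triisopropylsilyloxy)phenyl group on C4β of unit M
Product: 11 T–M with a 2,6-bis(benzyloxy)-4-(triisopropylsilyloxy)phenyl group on C4β of unit M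
Conditions: BnBr, K2CO3, Bu4NI (cat.), acetone, 45 °C
Reagents that add atoms: benzyl bromide, BrCc1ccccc1
Why: Williamson etherification of the two remaining phenols; the aryl triisopropylsilyl ether should survive anhydrous carbonate in acetone.

Step 10
Reactants: 11 T–M with a 2,6-bis(benzyloxy)-4-(triisopropylsilyloxy)phenyl group on C4β of unit M
Product: 12 T–M–aryl phenol: T–M with a 2,6-bis(benzyloxy)-4-hydroxyphenyl group on C4β of unit M
Conditions: Bu4NF, AcOH, THF, 0 °C
Reagents that add atoms: none
Why: Fluoride cleavage of the aryl silyl ether driven by Si–F bond formation; acetic acid buffers the phenoxide.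

Step 11
Reactants: 12 T–M–aryl phenol
Product: 13 T–M with a 2,6-bis(benzyloxy)-4-hydroxy-3-iodophenyl group on C4β of unit M
Conditions: NIS (1.0 equiv), NaHCO3, CH2Cl2, −40 → 0 °C
Reagents that add atoms: N-iodosuccinimide, O=C1CCC(=O)N1I
Why: Electrophilic iodination ortho to the free phenol; the para position is occupied, the two ortho positions are equivalent by rotation about the aryl–C4 bond, and every other electron-rich ring is an ether that is fully substituted or deactivated by bromine.

Step 12
Reactants: 13 T–M with a 2,6-bis(benzyloxy)-4-hydroxy-3-iodophenyl group on C4β of unit M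
Product: 16 T–M with a 2,6-bis(benzyloxy)-3-(trimethylsilyl)-4-(trifluoromethylsulfonyloxy)phenyl group on C4β of unit M, via O-trimethylsilyl ether 14 (not isolated), via lithium 2-silylphenoxide 15 (not isolated)
Conditions: HN(SiMe3)2, THF, 65 °C, then evaporation; n-BuLi (1.05 equiv), THF, −100 → −78 °C; Tf2O, −100 → −78 °C
Reagents that add atoms: hexamethyldisilazane, C[Si](C)(C)N[Si](C)(C)C; trifluoromethanesulfonic anhydride, O=S(=O)(OS(=O)(=O)C(F)(F)F)C(F)(F)F
Why: The standard route to 2-silylaryl triflates: O-silylation, iodine–lithium exchange, anionic 1,3 O→C silyl shift (retro-Brook rearrangement) and O-triflation; iodine exchanges far faster than bromine, so one equivalent of n-BuLi at −100 °C should leave both C8 bromides in place.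

Step 13
Reactants: 17 (S)-4-benzyl-2-oxazolidinone; 18 benzyloxyacetyl chloride
Product: 19 (S)-4-benzyl-3-(2-benzyloxyacetyl)oxazolidin-2-one
Conditions: n-BuLi, THF, −78 °C; then 18, −78 → 0 °C
Reagents that add atoms: none
Why: N-Acylation of the lithiated oxazolidinone by the acid chloride.

Step 14
Reactants: 19 (S)-4-benzyl-3-(2-benzyloxyacetyl)oxazolidin-2-one; 20 3,4-bis(benzyloxy)benzaldehyde
Product: 22 (S)-4-benzyl-3-[(2S,3R)-2-benzyloxy-3-[3,4-bis(benzyloxy)phenyl]-3-hydroxypropanoyl]oxazolidin-2-one, via Z-dibutylboron enolate 21 (not isolated)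
Conditions: Bu2BOTf, Et3N, CH2Cl2, −78 → 0 °C; 20, −78 → 0 °C; pH 7 buffer, MeOH, H2O2, 0 °C
Reagents that add atoms: none
Why: Evans syn-glycolate aldol: the Z boron enolate reacts through a Zimmerman–Traxler chair on the face away from the benzyl group of the (S)-auxiliary, with the auxiliary and enolate dipoles opposed, which sets (2S,3R), the syn pair that becomes C3 and C2 of unit L.

Step 15
Reactants: 22 (S)-4-benzyl-3-[(2S,3R)-2-benzyloxy-3-[3,4-bis(benzyloxy)phenyl]-3-hydroxypropanoyl]oxazolidin-2-one
Product: 23 (2S,3R)-2-benzyloxy-3-[3,4-bis(benzyloxy)phenyl]-3-hydroxy-N-methoxy-N-methylpropanamide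
Conditions: MeNH(OMe)·HCl, AlMe3, CH2Cl2, −20 → 0 °C; aqueous potassium sodium tartrate
Reagents that add atoms: N,O-dimethylhydroxylamine hydrochloride, CNOC.Cl
Why: Aluminium amide transamidation of the N-acyl oxazolidinone to the Weinreb amide, assisted by the free β-hydroxyl through an aluminium chelate; no stereocentre is touched and auxiliary 17 is recovered.

Step 16
Reactants: 16 T–M with a 2,6-bis(benzyloxy)-3-(trimethylsilyl)-4-(trifluoromethylsulfonyloxy)phenyl group on C4β of unit M; 23 (2S,3R)-2-benzyloxy-3-[3,4-bis(benzyloxy)phenyl]-3-hydroxy-N-methoxy-N-methylpropanamide (2 equiv)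
Product: 27 benzylated dibromo trimer with unit L as the 2,3-cis-3-benzyloxyflavan-4-one, via potassium alkoxide 24 (not isolated), via aryne 25 (not isolated), via hemiaminal alkoxide 26 (not isolated)
Conditions: 23, KN(SiMe3)2 (1.9 equiv), THF, −78 °C; then 16, CsF, 18-crown-6, THF, −78 → −20 °C; pH 7 phosphate buffer, −20 °C
Reagents that add atoms: none
Why: Proposed new method: KN(SiMe3)2 turns 23 into alkoxide 24, and fluoride (helped by the alkoxide, whose silyl ether fluoride recycles) strips Me3Si from 16 with loss of triflate to give aryne 25. The closest known reaction type is the aryne annulation of ortho-hydroxyaryl esters to xanthones (O-arylation, then intramolecular acyl capture); new here are an aliphatic aldol-type alkoxide as the nucleophile and a Weinreb amide as the internal acyl acceptor. The alkoxide adds to the aryne carbon remote from the flanking benzyloxy group, which is the more linear and more electrophilic carbon of a 3-alkoxyaryne and also the less hindered one; this forms O1–C8a and leaves the aryl anion on C4a beside the inductively stabilising oxygen. The anion attacks the amide carbonyl in a 6-exo-trig closure (ring O1–C2–C3–C4–C4a–C8a) to give hemiaminal alkoxide 26, held by potassium chelation to the N-methoxy oxygen, so the ketone appears only on buffered work-up and never meets base. No stereocentre is created in 27 (C4 of 26 is lost on collapse), and C2 and C3 are carried in unchanged from 23 because no bond at either centre is broken. The selectivity needed is regiochemical: it is secured by the C5 benzyloxy group next to the triple bond, and attachment of unit M at C6 follows from its position between the two benzyloxy groups. The syn pair survives only if arylation outruns retro-aldol cleavage of 24, which is why 24 is formed at −78 °C, used in excess and kept at or below −20 °C; HN(SiMe3)2 is the only proton source, and the intramolecular acyl capture should outpace its hindered N–H.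

Step 17
Reactants: 27 benzylated dibromo trimer with unit L as the 2,3-cis-3-benzyloxyflavan-4-one
Product: 28 benzylated dibromo trimer with unit L as the 3-benzyloxyflavan-4-ol (C4 epimers, both usable)
Conditions: NaBH4, CeCl3·7H2O, THF/MeOH, −40 °C
Reagents that add atoms: none
Why: Luche-type carbonyl reduction; the cerium chloride/methanol medium is not basic, so the enolisable cis C3 centre and the O1–C2 bond β to the carbonyl should be left alone, and the new C4 centre is removed in the next step.

Step 18
Reactants: 28 benzylated dibromo trimer with unit L as the 3-benzyloxyflavan-4-ol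
Product: 29 pentadeca-O-benzyl-8(T),8(M)-dibromo trimer: epicatechin-(4β→6)-epicatechin-(4β→6)-epicatechin with all fifteen hydroxyls benzylated and bromine on C8 of units T and M
Conditions: Et3SiH (excess), CF3CO2H, CH2Cl2, −40 → −10 °C
Reagents that add atoms: none
Why: Ionic hydrogenation: acid ionises the C4 alcohol to the cation stabilised by the 5,7-dioxygenated ring and O1, and the silane delivers hydride; low temperature and excess silane should keep the interflavan bonds intact and outcompete attack by arenes.

Step 19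
Reactants: 29 pentadeca-O-benzyl-8(T),8(M)-dibromo trimer
Product: 30 epicatechin-(4β→6)-epicatechin-(4β→6)-epicatechin (CNP0163146.2)
Conditions: H2 (1 atm), Pd(OH)2/C, NaOAc, THF/MeOH/H2O, rt
Reagents that add atoms: none
Why: Hydrogenolysis of fifteen benzyl ethers and hydrodebromination of both aryl bromides over the same catalyst; acetate takes up the HBr so that the acid-labile interflavan bonds are not cleaved.

## Compound list

1 | (−)-epicatechin | Oc1cc(O)c2c(c1)O[C@H](c1ccc(O)c(O)c1)[C@H](O)C2 | starting material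
2 | 5,7,3',4'-tetra-O-benzyl-(−)-epicatechin | c9ccccc9COc1cc(OCc9ccccc9)c2c(c1)O[C@H](c1ccc(OCc9ccccc9)c(OCc9ccccc9)c1)[C@H](O)C2 | intermediate
3 | 8-bromo-5,7,3',4'-tetra-O-benzyl-(−)-epicatechin | c9ccccc9COc1cc(OCc9ccccc9)c2c(c1Br)O[C@H](c1ccc(OCc9ccccc9)c(OCc9ccccc9)c1)[C@H](O)C2 | intermediate
4 | 8-bromo-3,5,7,3',4'-penta-O-benzyl-(−)-epicatechin | c9ccccc9COc1cc(OCc9ccccc9)c2c(c1Br)O[C@H](c1ccc(OCc9ccccc9)c(OCc9ccccc9)c1)[C@H](OCc9ccccc9)C2 | intermediate
5 | 8-bromo-3,5,7,3',4'-penta-O-benzyl-4β-(2-ethoxyethoxy)epicatechin | c9ccccc9COc1cc(OCc9ccccc9)c2c(c1Br)O[C@H](c1ccc(OCc9ccccc9)c(OCc9ccccc9)c1)[C@H](OCc9ccccc9)[C@H]2OCCOCC | intermediate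
6 | 8-bromo-3,5,7,3',4'-penta-O-benzyl-4β-(2,6-dimethylphenylthio)epicatechin | c9ccccc9COc1cc(OCc9ccccc9)c2c(c1Br)O[C@H](c1ccc(OCc9ccccc9)c(OCc9ccccc9)c1)[C@H](OCc9ccccc9)[C@H]2Sc1c(C)cccc1C | intermediate
7 | T–M sulfide (4β→6 dimer, 4β-(2,6-dimethylphenylthio) on unit M) | c9ccccc9COc1cc(OCc9ccccc9)c2c(c1Br)O[C@H](c1ccc(OCc9ccccc9)c(OCc9ccccc9)c1)[C@H](OCc9ccccc9)[C@H]2c1c(OCc9ccccc9)c(Br)c2c(c1OCc9ccccc9)[C@H](Sc1c(C)cccc1C)[C@@H](OCc9ccccc9)[C@@H](c1ccc(OCc9ccccc9)c(OCc9ccccc9)c1)O2 | intermediate
8 | phloroglucinol | Oc1cc(O)cc(O)c1 | starting material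
9 | T–M with 2,4,6-trihydroxyphenyl on C4β of unit M | c9ccccc9COc1cc(OCc9ccccc9)c2c(c1Br)O[C@H](c1ccc(OCc9ccccc9)c(OCc9ccccc9)c1)[C@H](OCc9ccccc9)[C@H]2c1c(OCc9ccccc9)c(Br)c2c(c1OCc9ccccc9)[C@H](c1c(O)cc(O)cc1O)[C@@H](OCc9ccccc9)[C@@H](c1ccc(OCc9ccccc9)c(OCc9ccccc9)c1)O2 | intermediate
10 | T–M with 2,6-dihydroxy-4-(triisopropylsilyloxy)phenyl on C4β of unit M | c9ccccc9COc1cc(OCc9ccccc9)c2c(c1Br)O[C@H](c1ccc(OCc9ccccc9)c(OCc9ccccc9)c1)[C@H](OCc9ccccc9)[C@H]2c1c(OCc9ccccc9)c(Br)c2c(c1OCc9ccccc9)[C@H](c1c(O)cc(O[Si](C(C)C)(C(C)C)C(C)C)cc1O)[C@@H](OCc9ccccc9)[C@@H](c1ccc(OCc9ccccc9)c(OCc9ccccc9)c1)O2 | intermediate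
11 | T–M with 2,6-bis(benzyloxy)-4-(triisopropylsilyloxy)phenyl on C4β of unit M | c9ccccc9COc1cc(OCc9ccccc9)c2c(c1Br)O[C@H](c1ccc(OCc9ccccc9)c(OCc9ccccc9)c1)[C@H](OCc9ccccc9)[C@H]2c1c(OCc9ccccc9)c(Br)c2c(c1OCc9ccccc9)[C@H](c1c(OCc9ccccc9)cc(O[Si](C(C)C)(C(C)C)C(C)C)cc1OCc9ccccc9)[C@@H](OCc9ccccc9)[C@@H](c1ccc(OCc9ccccc9)c(OCc9ccccc9)c1)O2 | intermediate
12 | T–M–aryl phenol (2,6-bis(benzyloxy)-4-hydroxyphenyl on C4β of unit M) | c9ccccc9COc1cc(OCc9ccccc9)c2c(c1Br)O[C@H](c1ccc(OCc9ccccc9)c(OCc9ccccc9)c1)[C@H](OCc9ccccc9)[C@H]2c1c(OCc9ccccc9)c(Br)c2c(c1OCc9ccccc9)[C@H](c1c(OCc9ccccc9)cc(O)cc1OCc9ccccc9)[C@@H](OCc9ccccc9)[C@@H](c1ccc(OCc9ccccc9)c(OCc9ccccc9)c1)O2 | intermediate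
13 | T–M with 2,6-bis(benzyloxy)-4-hydroxy-3-iodophenyl on C4β of unit M | c9ccccc9COc1cc(OCc9ccccc9)c2c(c1Br)O[C@H](c1ccc(OCc9ccccc9)c(OCc9ccccc9)c1)[C@H](OCc9ccccc9)[C@H]2c1c(OCc9ccccc9)c(Br)c2c(c1OCc9ccccc9)[C@H](c1c(OCc9ccccc9)cc(O)c(I)c1OCc9ccccc9)[C@@H](OCc9ccccc9)[C@@H](c1ccc(OCc9ccccc9)c(OCc9ccccc9)c1)O2 | intermediate
14 | O-trimethylsilyl ether of 13 | c9ccccc9COc1cc(OCc9ccccc9)c2c(c1Br)O[C@H](c1ccc(OCc9ccccc9)c(OCc9ccccc9)c1)[C@H](OCc9ccccc9)[C@H]2c1c(OCc9ccccc9)c(Br)c2c(c1OCc9ccccc9)[C@H](c1c(OCc9ccccc9)cc(O[Si](C)(C)C)c(I)c1OCc9ccccc9)[C@@H](OCc9ccccc9)[C@@H](c1ccc(OCc9ccccc9)c(OCc9ccccc9)c1)O2 | intermediate (not isolated)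
15 | lithium phenoxide with trimethylsilyl on the ortho carbon (after O→C silyl shift) | c9ccccc9COc1cc(OCc9ccccc9)c2c(c1Br)O[C@H](c1ccc(OCc9ccccc9)c(OCc9ccccc9)c1)[C@H](OCc9ccccc9)[C@H]2c1c(OCc9ccccc9)c(Br)c2c(c1OCc9ccccc9)[C@H](c1c(OCc9ccccc9)cc([O-])c([Si](C)(C)C)c1OCc9ccccc9)[C@@H](OCc9ccccc9)[C@@H](c1ccc(OCc9ccccc9)c(OCc9ccccc9)c1)O2.[Li+] | intermediate (not isolated)
16 | T–M with 2,6-bis(benzyloxy)-3-(trimethylsilyl)-4-(trifluoromethylsulfonyloxy)phenyl on C4β of unit M | c9ccccc9COc1cc(OCc9ccccc9)c2c(c1Br)O[C@H](c1ccc(OCc9ccccc9)c(OCc9ccccc9)c1)[C@H](OCc9ccccc9)[C@H]2c1c(OCc9ccccc9)c(Br)c2c(c1OCc9ccccc9)[C@H](c1c(OCc9ccccc9)cc(OS(=O)(=O)C(F)(F)F)c([Si](C)(C)C)c1OCc9ccccc9)[C@@H](OCc9ccccc9)[C@@H](c1ccc(OCc9ccccc9)c(OCc9ccccc9)c1)O2 | intermediate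
17 | (S)-4-benzyl-2-oxazolidinone | O=C1N[C@@H](Cc2ccccc2)CO1 | starting material
18 | benzyloxyacetyl chloride | O=C(Cl)COCc1ccccc1 | starting material
19 | (S)-4-benzyl-3-(2-benzyloxyacetyl)oxazolidin-2-one | O=C1OC[C@H](Cc2ccccc2)N1C(=O)COCc1ccccc1 | intermediate
20 | 3,4-bis(benzyloxy)benzaldehyde | O=Cc1ccc(OCc2ccccc2)c(OCc2ccccc2)c1 | starting material
21 | Z-dibutylboron enolate of 19 | CCCCB(CCCC)O/C(=C\OCc1ccccc1)N1C(=O)OC[C@@H]1Cc1ccccc1 | intermediate (not isolated)
22 | (S)-4-benzyl-3-[(2S,3R)-2-benzyloxy-3-[3,4-bis(benzyloxy)phenyl]-3-hydroxypropanoyl]oxazolidin-2-one | O=C1OC[C@H](Cc2ccccc2)N1C(=O)[C@@H](OCc1ccccc1)[C@@H](c1ccc(OCc2ccccc2)c(OCc2ccccc2)c1)O | intermediate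
23 | (2S,3R)-2-benzyloxy-3-[3,4-bis(benzyloxy)phenyl]-3-hydroxy-N-methoxy-N-methylpropanamide | CON(C)C(=O)[C@@H](OCc1ccccc1)[C@@H](c1ccc(OCc2ccccc2)c(OCc2ccccc2)c1)O | intermediate
24 | potassium alkoxide of 23 | CON(C)C(=O)[C@@H](OCc1ccccc1)[C@@H](c1ccc(OCc2ccccc2)c(OCc2ccccc2)c1)[O-].[K+] | intermediate (not isolated)
25 | aryne from 16 (triple bond between the former C–OTf and C–Si carbons) | c9ccccc9COc1cc(OCc9ccccc9)c2c(c1Br)O[C@H](c1ccc(OCc9ccccc9)c(OCc9ccccc9)c1)[C@H](OCc9ccccc9)[C@H]2c1c(OCc9ccccc9)c(Br)c2c(c1OCc9ccccc9)[C@H](C1=C(OCc9ccccc9)C#CC=C1OCc9ccccc9)[C@@H](OCc9ccccc9)[C@@H](c1ccc(OCc9ccccc9)c(OCc9ccccc9)c1)O2 | intermediate (not isolated)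
26 | potassium hemiaminal alkoxide (ring C of unit L closed, C4 bearing O− and N(OMe)Me) | c9ccccc9COc1cc(OCc9ccccc9)c2c(c1Br)O[C@H](c1ccc(OCc9ccccc9)c(OCc9ccccc9)c1)[C@H](OCc9ccccc9)[C@H]2c1c(OCc9ccccc9)c(Br)c2c(c1OCc9ccccc9)[C@H](c1c(OCc9ccccc9)cc3c(c1OCc9ccccc9)C([O-])(N(C)OC)[C@@H](OCc9ccccc9)[C@@H](c1ccc(OCc9ccccc9)c(OCc9ccccc9)c1)O3)[C@@H](OCc9ccccc9)[C@@H](c1ccc(OCc9ccccc9)c(OCc9ccccc9)c1)O2.[K+] | intermediate (not isolated)
27 | benzylated dibromo trimer, unit L as 2,3-cis-3-benzyloxyflavan-4-one | c9ccccc9COc1cc(OCc9ccccc9)c2c(c1Br)O[C@H](c1ccc(OCc9ccccc9)c(OCc9ccccc9)c1)[C@H](OCc9ccccc9)[C@H]2c1c(OCc9ccccc9)c(Br)c2c(c1OCc9ccccc9)[C@H](c1c(OCc9ccccc9)cc3c(c1OCc9ccccc9)C(=O)[C@@H](OCc9ccccc9)[C@@H](c1ccc(OCc9ccccc9)c(OCc9ccccc9)c1)O3)[C@@H](OCc9ccccc9)[C@@H](c1ccc(OCc9ccccc9)c(OCc9ccccc9)c1)O2 | intermediate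
28 | benzylated dibromo trimer, unit L as 3-benzyloxyflavan-4-ol (C4 undefined) | c9ccccc9COc1cc(OCc9ccccc9)c2c(c1Br)O[C@H](c1ccc(OCc9ccccc9)c(OCc9ccccc9)c1)[C@H](OCc9ccccc9)[C@H]2c1c(OCc9ccccc9)c(Br)c2c(c1OCc9ccccc9)[C@H](c1c(OCc9ccccc9)cc3c(c1OCc9ccccc9)C(O)[C@@H](OCc9ccccc9)[C@@H](c1ccc(OCc9ccccc9)c(OCc9ccccc9)c1)O3)[C@@H](OCc9ccccc9)[C@@H](c1ccc(OCc9ccccc9)c(OCc9ccccc9)c1)O2 | intermediate
29 | pentadeca-O-benzyl-8(T),8(M)-dibromo trimer | c9ccccc9COc1cc(OCc9ccccc9)c2c(c1Br)O[C@H](c1ccc(OCc9ccccc9)c(OCc9ccccc9)c1)[C@H](OCc9ccccc9)[C@H]2c1c(OCc9ccccc9)c(Br)c2c(c1OCc9ccccc9)[C@H](c1c(OCc9ccccc9)cc3c(c1OCc9ccccc9)C[C@@H](OCc9ccccc9)[C@@H](c1ccc(OCc9ccccc9)c(OCc9ccccc9)c1)O3)[C@@H](OCc9ccccc9)[C@@H](c1ccc(OCc9ccccc9)c(OCc9ccccc9)c1)O2 | intermediate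
30 | epicatechin-(4β→6)-epicatechin-(4β→6)-epicatechin (CNP0163146.2) | Oc1cc(O)c2c(c1)O[C@H](c1ccc(O)c(O)c1)[C@H](O)[C@H]2c1c(O)cc2c(c1O)[C@H](c1c(O)cc3c(c1O)C[C@@H](O)[C@@H](c1ccc(O)c(O)c1)O3)[C@@H](O)[C@@H](c1ccc(O)c(O)c1)O2 | target

## Step count and least certain steps

Total: 19 steps. Longest linear sequence: 16 steps (steps 1–12 and 16–19); steps 13–15 form the side branch.

Step 16 (key step, new method). The likely failures are processes that compete with arylation and ring closure:
- retro-aldol fragmentation of alkoxide 24 before it meets the aryne, with loss of material and scrambling of the syn pair on re-addition;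
- protonation of the C4a aryl anion before it reaches the amide, which gives an open aryl ether;
- early collapse of 26 in the basic mixture, followed by enolisation or ring opening of the ketone;
- loss of regiocontrol in the alkoxide addition.

Fallback by known chemistry: the sequence sets out from sulfide 7 and building block 4. Silver-promoted ionisation of 7 (AgBF4, 2,6-di-tert-butyl-4-methylpyridine, THF, 0 °C) in the presence of excess 4 gives the C4(M)→C6(L) bond by the same halogen-capped cation coupling as step 6 and yields the tribromo pentadeca-O-benzyl trimer F1. Hydrogenolysis as in step 19 returns to the route at target 30. This gives up the aryne construction of ring C and uses the established interflavan coupling for both links.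

Step 6. The cation may condense with C6 of a second molecule of 5 or of product 7 (oligomerisation), attack at the hindered, bromine-deactivated C6 of 6 may be slow, and the sulfide may ionise or pass on its sulfur under the Lewis acid. Fallback with the roles exchanged: from 6 and 5, sulfide 6 is ionised with AgBF4 and hindered pyridine base in THF in the presence of excess 5, whose ether leaving group is inert to silver. This gives T–M ether F2, which is then ionised with BF3·OEt2 in the presence of excess 8 and returns to the route at 9.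

Step 8. Site selectivity of the silylation may be incomplete (reaction at an ortho hydroxyl, or silyl migration between phenols). Fallback that differentiates the oxygens before the C–C bond is made: 8 is mono-silylated to 5-(triisopropylsilyloxy)benzene-1,3-diol F3, and F3 is coupled with 7 under the conditions of step 7. Attack should prefer the carbon between the two free hydroxyls, the only position not next to the silyl ether, and the product is 10, where the route is rejoined.

Step 12. Partial bromine–lithium exchange at the capped positions, silyl transfer between molecules, or triflation before the silyl shift is complete would all lower the return. Fallback without lithium: from 13, i-PrMgCl·LiCl (2.2 equiv, THF, −40 °C) deprotonates the phenol and exchanges only the iodide, since aryl bromides are inert under these conditions. Me3SiCl then silylates carbon and oxygen, aqueous work-up frees the phenol to give C-silyl phenol F4, and Tf2O/pyridine returns to the route at 16.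

Step 17. Enolisation toward C3 (epimerisation to the trans isomer) or β-elimination of the O1 phenoxide (ring opening, loss of C2) may occur if the medium turns basic. Fallback without a basic hydride: ketone 27 is taken directly to 29 by ionic hydrogenation with excess Et3SiH in CF3CO2H/CH2Cl2 (0 °C → rt), which replaces steps 17 and 18, rejoins the route at 29 and makes no new compound.

## Further compounds

F1 | step 16 | pentadeca-O-benzyl-8(T),8(M),8(L)-tribromo trimer | c9ccccc9COc1cc(OCc9ccccc9)c2c(c1Br)O[C@H](c1ccc(OCc9ccccc9)c(OCc9ccccc9)c1)[C@H](OCc9ccccc9)[C@H]2c1c(OCc9ccccc9)c(Br)c2c(c1OCc9ccccc9)[C@H](c1c(OCc9ccccc9)c(Br)c3c(c1OCc9ccccc9)C[C@@H](OCc9ccccc9)[C@@H](c1ccc(OCc9ccccc9)c(OCc9ccccc9)c1)O3)[C@@H](OCc9ccccc9)[C@@H](c1ccc(OCc9ccccc9)c(OCc9ccccc9)c1)O2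
F2 | step 6 | T–M ether (4β→6 dimer, 4β-(2-ethoxyethoxy) on unit M) | c9ccccc9COc1cc(OCc9ccccc9)c2c(c1Br)O[C@H](c1ccc(OCc9ccccc9)c(OCc9ccccc9)c1)[C@H](OCc9ccccc9)[C@H]2c1c(OCc9ccccc9)c(Br)c2c(c1OCc9ccccc9)[C@H](OCCOCC)[C@@H](OCc9ccccc9)[C@@H](c1ccc(OCc9ccccc9)c(OCc9ccccc9)c1)O2
F3 | step 8 | 5-(triisopropylsilyloxy)benzene-1,3-diol | Oc1cc(O)cc(O[Si](C(C)C)(C(C)C)C(C)C)c1
F4 | step 12 | T–M with 2,6-bis(benzyloxy)-4-hydroxy-3-(trimethylsilyl)phenyl on C4β of unit M | c9ccccc9COc1cc(OCc9ccccc9)c2c(c1Br)O[C@H](c1ccc(OCc9ccccc9)c(OCc9ccccc9)c1)[C@H](OCc9ccccc9)[C@H]2c1c(OCc9ccccc9)c(Br)c2c(c1OCc9ccccc9)[C@H](c1c(OCc9ccccc9)cc(O)c([Si](C)(C)C)c1OCc9ccccc9)[C@@H](OCc9ccccc9)[C@@H](c1ccc(OCc9ccccc9)c(OCc9ccccc9)c1)O2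
F0 | step 17 | none | none
A1 | alternative 1 | diazo ketone on C4β of benzylated unit T, 2-benzyloxyvinyl on the carbonyl | c9ccccc9COc1cc(OCc9ccccc9)c2c(c1)O[C@H](c1ccc(OCc9ccccc9)c(OCc9ccccc9)c1)[C@H](OCc9ccccc9)[C@H]2C(=[N+]=[N-])C(=O)C(=C)OCc9ccccc9
A2 | alternative 1 | ethynyloxy(triisopropyl)silane | C#CO[Si](C(C)C)(C(C)C)C(C)C
A3 | alternative 1 | unit T bearing a 2-benzyloxy-4-hydroxy-6-(triisopropylsilyloxy)phenyl ring on C4β | c9ccccc9COc1cc(OCc9ccccc9)c2c(c1)O[C@H](c1ccc(OCc9ccccc9)c(OCc9ccccc9)c1)[C@H](OCc9ccccc9)[C@H]2c1c(OCc9ccccc9)cc(O)cc1O[Si](C(C)C)(C(C)C)C(C)C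
A4 | alternative 2 | keto aldehyde: ring A of unit M with a diaryl ketone on C4a and an O-CH(aryl)-CHO ether on C8a | c9ccccc9COc1cc(OCc9ccccc9)c2c(c1)O[C@H](c1ccc(OCc9ccccc9)c(OCc9ccccc9)c1)[C@H](OCc9ccccc9)[C@H]2c1c(OCc9ccccc9)cc(O[C@@H](C=O)c3ccc(OCc9ccccc9)c(OCc9ccccc9)c3)c(c1OCc9ccccc9)C(=O)c1c(OCc9ccccc9)cc(O[Si](C(C)C)(C(C)C)C(C)C)cc1OCc9ccccc9
A5 | alternative 2 | benzylated T–M dimer as the cis-3,4-diol with the placeholder aryl on C4 | c9ccccc9COc1cc(OCc9ccccc9)c2c(c1)O[C@H](c1ccc(OCc9ccccc9)c(OCc9ccccc9)c1)[C@H](OCc9ccccc9)[C@H]2c1c(OCc9ccccc9)cc2c(c1OCc9ccccc9)[C@](O)(c1c(OCc9ccccc9)cc(O[Si](C(C)C)(C(C)C)C(C)C)cc1OCc9ccccc9)[C@@H](O)[C@@H](c1ccc(OCc9ccccc9)c(OCc9ccccc9)c1)O2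
A6 | alternative 3 | bromo formate: T–M–aryl phenol with a 3-aryl-3-bromo-2-formyloxypropyl chain ortho to the hydroxyl | c9ccccc9COc1cc(OCc9ccccc9)c2c(c1)O[C@H](c1ccc(OCc9ccccc9)c(OCc9ccccc9)c1)[C@H](OCc9ccccc9)[C@H]2c1c(OCc9ccccc9)cc2c(c1OCc9ccccc9)[C@H](c1c(OCc9ccccc9)cc(O)c(c1OCc9ccccc9)C[C@@H](OC=O)[C@H](c3ccc(OCc9ccccc9)c(OCc9ccccc9)c3)Br)[C@@H](OCc9ccccc9)[C@@H](c1ccc(OCc9ccccc9)c(OCc9ccccc9)c1)O2
A7 | alternative 3 | benzylated trimer with unit L as its 3-O-formate | c9ccccc9COc1cc(OCc9ccccc9)c2c(c1)O[C@H](c1ccc(OCc9ccccc9)c(OCc9ccccc9)c1)[C@H](OCc9ccccc9)[C@H]2c1c(OCc9ccccc9)cc2c(c1OCc9ccccc9)[C@H](c1c(OCc9ccccc9)cc3c(c1OCc9ccccc9)C[C@@H](OC=O)[C@@H](c1ccc(OCc9ccccc9)c(OCc9ccccc9)c1)O3)[C@@H](OCc9ccccc9)[C@@H](c1ccc(OCc9ccccc9)c(OCc9ccccc9)c1)O2
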